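The disconnection on which everything rests is the bond between C5' of the 2,2'-bithiophene (the sulfur-adjacent α-carbon of the second thiophene ring) and the exocyclic, oxygen-bearing CH2 carbon. A Pd/Cu-catalysed Migita–Kosugi–Stille coupling joins the fully elaborated 5'-bromo-bithiophene butynyl ester with (tributylstannyl)methyl 3-methylbutanoate, so the CH2 carbon arrives with its isovalerate ester intact and the target is completed in one neutral operation. The step exploits the easy oxidative addition of the thiophene α-C–Br bond and the preferential transfer of an α-acyloxy carbon from tin. The bromide precursor comes from mono-Sonogashira coupling of 5,5'-dibromo-2,2'-bithiophene; the stannane from acylation of (tributylstannyl)methanol.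

Key step: step 4

Remark: the target has no stereocentre, so no configuration has to be set; (tributylstannyl)methanol is taken as a purchasable reagent.

Step 1
Reactants: 1 but-3-yn-1-ol; 2 3-methylbutanoyl chloride (isovaleryl chloride)
Product: 3 but-3-yn-1-yl 3-methylbutanoate
Conditions: Et3N (1.5 equiv), DMAP (cat.), CH2Cl2, 0 °C to rt
Reagents that add atoms: none
Why: DMAP-catalysed O-acylation (nucleophilic acyl substitution) of a primary alcohol by an acid chloride; the terminal alkyne is inert.

Step 2
Reactants: 3 but-3-yn-1-yl 3-methylbutanoate; 4 5,5'-dibromo-2,2'-bithiophene (3 equiv)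
Product: 5 4-(5'-bromo-[2,2'-bithiophen]-5-yl)but-3-yn-1-yl 3-methylbutanoate
Conditions: PdCl2(PPh3)2 (3 mol %), CuI (5 mol %), Et3N/THF, degassed, 50 °C, slow addition of 3; excess 4 recovered by chromatography
Reagents that add atoms: none
Why: Sonogashira coupling at a thiophene α-C–Br bond, where the excess of symmetrical 4 and slow addition of 3 bias the statistics towards mono-alkynylation; 4, 5 and the bis-alkyne differ by one ester each and should separate by polarity, and the ester tolerates the amine base.

Step 3
Reactants: 6 (tributylstannyl)methanol; 2 3-methylbutanoyl chloride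
Product: 7 (tributylstannyl)methyl 3-methylbutanoate
Conditions: Et3N (1.5 equiv), DMAP (cat.), CH2Cl2, 0 °C to rt; chromatography on Et3N-deactivated silica
Reagents that add atoms: none
Why: DMAP-catalysed O-acylation of the α-stannyl primary alcohol; the amine scavenges HCl so that the acid-labile Sn–CH2 bond is not protodestannylated.

Step 4
Reactants: 5 4-(5'-bromo-[2,2'-bithiophen]-5-yl)but-3-yn-1-yl 3-methylbutanoate; 7 (tributylstannyl)methyl 3-methylbutanoate (1.3 equiv)
Product: 8 4-[5'-{[(3-methylbutanoyl)oxy]methyl}-[2,2'-bithiophen]-5-yl]but-3-yn-1-yl 3-methylbutanoate (target)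
Conditions: Pd(PPh3)4 (5 mol %), CuI (10 mol %), 1,4-dioxane, degassed, 90 °C; tin residues removed on K2CO3-doped silica
Reagents that add atoms: none
Why: Pd(0) adds oxidatively to the C5'–Br bond of 5 (thiophene α-position), the acyloxymethyl group of 7 is passed from tin via copper to palladium, and reductive elimination forms the C5'–CH2 bond and releases 8 directly. The closest known reaction type is the Migita–Kosugi–Stille coupling of α-oxygenated methylstannanes (hydroxymethyl and alkoxymethyl transfer to aryl bromides), helped by the copper-assisted transmetalation known for α-acyloxy stannanes. No ring is closed and no stereocentre is formed. The selectivity needed is transfer of the CH2O carbon in preference to the three butyl groups, which the α-oxygen (inductive activation of the Sn–CH2 bond) and coordination of the ester carbonyl to copper should secure. Chemoselectivity follows from the single C–Br bond in 5 and from the neutral, base-free medium, which should leave both isovalerate esters and the internal alkyne untouched; holding the temperature at 90 °C with a PPh3-ligated catalyst should keep Pd(0) from ionising the new thienylmethyl ester.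

Compound list
1 | but-3-yn-1-ol | C#CCCO | starting material
2 | 3-methylbutanoyl chloride (isovaleryl chloride) | CC(C)CC(=O)Cl | starting material
3 | but-3-yn-1-yl 3-methylbutanoate | CC(C)CC(=O)OCCC#C | intermediate
4 | 5,5'-dibromo-2,2'-bithiophene | Brc1ccc(-c2ccc(Br)s2)s1 | starting material
5 | 4-(5'-bromo-[2,2'-bithiophen]-5-yl)but-3-yn-1-yl 3-methylbutanoate | CC(C)CC(=O)OCCC#Cc1ccc(-c2ccc(Br)s2)s1 | intermediate
6 | (tributylstannyl)methanol | CCCC[Sn](CCCC)(CCCC)CO | starting material
7 | (tributylstannyl)methyl 3-methylbutanoate | CCCC[Sn](CCCC)(CCCC)COC(=O)CC(C)C | intermediate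
8 | 4-[5'-{[(3-methylbutanoyl)oxy]methyl}-[2,2'-bithiophen]-5-yl]but-3-yn-1-yl 3-methylbutanoate | CC(C)CC(=O)OCCC#Cc1ccc(-c2ccc(COC(=O)CC(C)C)s2)s1 | target

Total step count: 4. Longest linear sequence: 3 steps (steps 1, 2, 4); the stannane branch (steps 3, 4) is 2 steps.

Steps most likely to fail

1. Step 4. Transfer of the acyloxymethyl group from tin may be slow relative to butyl transfer or protodestannylation, or Pd(0) may ionise the newly formed thienylmethyl ester. Fallback: setting out from 5, the free alcohol 6 is used in a Migita–Kosugi hydroxymethylation (Pd(PPh3)4, 1,4-dioxane, 90 °C), which should give 4-[5'-(hydroxymethyl)-[2,2'-bithiophen]-5-yl]but-3-yn-1-yl 3-methylbutanoate F1. This alcohol is then acylated with 2 (Et3N, DMAP, CH2Cl2, 0 °C), coming back to the route at 8. The C5'–CH2 bond is thus formed with the hydroxymethyl donor and the ester is installed afterwards.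

2. Step 2. The second C–Br bond may couple at a comparable rate, so that bis-alkynylation erodes the supply of 5. Fallback: setting out from 3, Sonogashira coupling (PdCl2(PPh3)2, CuI, Et3N/THF, 50 °C) with 5-bromo-2,2'-bithiophene F2 (purchased), which has a single reactive site, should give 4-([2,2'-bithiophen]-5-yl)but-3-yn-1-yl 3-methylbutanoate F3. Electrophilic bromination with NBS (1.0 equiv, DMF, 0 °C, dark) at the only free thiophene α-position (C5') then comes back to the route at 5.

3. Step 3. The Sn–CH2 bond may be cleaved by adventitious HCl during acylation or on silica during purification. Fallback: setting out from 6, iodination with PPh3 and N-iodosuccinimide (THF, 0 °C) should give tributyl(iodomethyl)stannane F4. SN2 displacement with cesium 3-methylbutanoate F5 (formed from isovaleric acid, CC(C)CC(=O)O, and Cs2CO3 in DMF, rt) then comes back to the route at 7. The ester C–O bond is made by carboxylate alkylation under acid-free conditions.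

Further compounds
F1 | step 4 | 4-[5'-(hydroxymethyl)-[2,2'-bithiophen]-5-yl]but-3-yn-1-yl 3-methylbutanoate | CC(C)CC(=O)OCCC#Cc1ccc(-c2ccc(CO)s2)s1
F2 | step 2 | 5-bromo-2,2'-bithiophene (purchased) | Brc1ccc(-c2cccs2)s1
F3 | step 2 | 4-([2,2'-bithiophen]-5-yl)but-3-yn-1-yl 3-methylbutanoate | CC(C)CC(=O)OCCC#Cc1ccc(-c2cccs2)s1
F4 | step 3 | tributyl(iodomethyl)stannane | CCCC[Sn](CCCC)(CCCC)CI
F5 | step 3 | cesium 3-methylbutanoate | CC(C)CC(=O)[O-].[Cs+]
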